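**Assumption.** The target SMILES carries no descriptor for the hindered biaryl axis, so the target is taken as the racemate and no axial configuration is set. Flavone numbering is used for both halves: unit 1 is the 4-methoxyphenyl flavone, unit 2 the 4-hydroxyphenyl flavone.

## Analysis of the target

The target 13 is a biflavone: two 2-aryl-4H-chromen-4-one units joined by one aryl–aryl bond from C6 of unit 1 (5,7-dihydroxy-4'-methoxyflavone) to C8 of unit 2 (5,7,4'-trihydroxyflavone). It has no stereocentre. The only stereogenic element is the biaryl axis, which has four ortho substituents (5-OH and 7-OH of unit 1, 7-OH and the O1-bearing C8a of unit 2). The sensitive functions are five free phenols (two chelated to the C4 carbonyls), two pyranone rings that open at O1–C2 in hot acid or base, and one aryl methyl ether on ring B of unit 1 that must survive every deprotection. Three things make the synthesis hard. The two halves are nearly the same flavone but must be joined as a hetero-dimer through different ring positions. The biaryl bond is tetra-ortho-substituted. And C6 of a 5,7-dialkoxyflavone lies between two alkoxy groups and is not where electrophiles attack; C8 is. The strategy rests on ring A of unit 1: the pyranone is attached to it through C4a–C4 and through either O1 or O5, and C6 and C8 are the two carbons ortho to O7. Opening the pyranone at O1–C2 and closing it onto the former O5 turns the former C8 into C6, so a C6-linked unit 1 is the isomer of a C8-linked one.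

## Retrosynthetic reasoning

**13 from 12.** The last operation forms no skeletal bond. The 5-OH of unit 2 in 13 is traced back to a methyl ether in 12. This methyl group is what keeps unit 2 from isomerizing in the preceding acid step. It differs from the 4'-methoxy group of unit 1 because it sits peri to the C4 carbonyl, so a chelating boron Lewis acid can remove it selectively. The forward step must be cold and anhydrous, because once the 5-OH of unit 2 is free, hot protic acid could make that half migrate as well.

**12 from 10 (through 11).** The O1–C2 bond of unit 1 in 12 is cut, and C2 is reconnected to the oxygen on the other side of the acyl carbon. This converts the C6–C8 biaryl of 12 into the C8–C8 biaryl of 10, with the open 1,3-diketone 11 as the shared intermediate. The gain is that both halves of 10 are 8-substituted flavones, which direct substitution of 5,7-dialkoxyflavones delivers. Cutting the biaryl bond of 12 itself would need a C6-functionalized unit 1 whose reacting carbon is flanked by two protected oxygens. The forward reaction is an acid-mediated equilibration that must isomerize unit 1 and leave unit 2 in place.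

**10 from 9.** Four O-benzyl groups are added back. Benzyl is chosen because hydrogenolysis removes it without touching either methyl ether. The 5-oxygen of unit 1 must be alkylated during iodination, since a free 5-OH would steer the electrophile to C6. All phenols are masked during the cross-coupling.

**9 from 4 and 8.** The C8–C8 biaryl bond is cut into the boronate 4 of unit 1 and the iodide 8 of unit 2. A cross-coupling is needed because the halves differ; a reductive homocoupling of two iodides would give a statistical mixture. The cut makes the route convergent, and each partner comes from a commercial flavone in three steps. The forward reaction must form a tetra-ortho-substituted biaryl.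

**4 from 3, 2 and 1.** The C–B bond of 4 comes from the C–I bond of 3. That bond comes from the C8–H bond of dibenzyl ether 2, which is made from acacetin 1. Both phenols of 1 are benzylated so that electrophilic substitution goes to C8.

**8 from 7, 6 and 5.** The C–I bond of 8 comes from C8–H of 7. Compound 7 is the 5-O-methyl ether of 6, and 6 is the 7,4'-dibenzyl ether of apigenin 5. The order uses the different acidity of the phenols: the two unchelated ones are benzylated first, which leaves the chelated 5-OH as the only site for the methyl group.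

## Alternatives that were turned down

**Alternative 1:** The benzo ring of unit 2 is disconnected at C5–C6 and grown onto a preformed 4-pyranone. The precursor A1 is a 2-aryl-4-pyranone. It carries an ester on the carbon that becomes C4a and a 1-aryl-2-oxopropyl chain on the carbon that becomes C8a. The aryl group of that chain is a symmetric 2,6-bis(benzyloxy)-4-silyloxyphenyl ring, the future ring A of unit 1.
- Forward key step: an excess of a hindered lithium amide forms the dienolate of A1. Its methyl ketone terminus attacks the ester carbon in a Claisen-type closure, and tautomerization gives the 5,7-diol A2.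
- For it: the future biaryl bond starts as an sp3 carbon–aryl bond, so no hindered cross-coupling is needed. The aryl ring is symmetric, so the later linkage position on unit 1 is fixed by construction and no isomer mixture arises. On both points it is stronger than the chosen route.
- Against it: A1 is a multi-step target in itself. 4-Pyranones are opened by amide bases and nucleophiles at C2 and C6. The benzylic CH between a 2,6-disubstituted aryl ring and two carbonyl-bearing carbons is hard to deprotonate, and the dienolate can also close through oxygen. After A2, unit 1 still has to be built: phenol protection, desilylation, pyranone construction and debenzylation.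
- Comparison: the linear sequence would be about twice as long. The chosen strategy takes every carbon from two commercial flavones and reaches the target in ten steps.

**Alternative 2:** The pyranone of unit 2 is disconnected at C2=C3 as an intramolecular Wittig olefination of an ester. The precursor A3 is a biphenyl in which the unit 2 ring carries an acyl ylide and, on the neighbouring oxygen, a 4-benzyloxybenzoate.
- Forward key step: on heating in an aromatic solvent the ylide carbon adds to the ester carbonyl and the phosphine oxide is lost, which gives flavone A4.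
- For it: the conditions are neutral, so benzyl and silyl ethers survive. Which oxygen becomes O1 is decided by which phenol is acylated, so unit 2 cannot form as the wrong isomer.
- Against it: the unit 2 ring of A3 needs three differentiated oxygens, and the one to be acylated is the most hindered, lying between the biaryl bond and the acyl group. The biphenyl is tetra-ortho-substituted, so a hindered coupling is still needed, though on simpler arenes than in the chosen route. Ester carbonyls are poor Wittig acceptors, and this one is shielded by the adjacent aryl ring. After A4, unit 1 is still missing.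
- Comparison: the regiochemistry is certain, but the step count is clearly higher. The chosen strategy has a weaker key step, but it is short and its by-product is recyclable starting material.

**Alternative 3:** The pyranone of unit 1 is disconnected at C4–C4a. The symmetric phenol A5 (A4 without its silyl group) would be added to an arylpropiolic ester and saponified to the (Z)-3-aryloxy-3-(4-methoxyphenyl)acrylic acid A6.
- Forward key step: activation of the acid of A6 with an anhydride or a dehydrating strong acid leads to acylation of the ortho carbon of the aryloxy ring. This gives A7, the pentabenzyl ether of the target, and hydrogenolysis would finish the synthesis.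
- For it: the two ortho carbons of A5 are equivalent, so closure at either gives the 6-linked flavone only. There is no equilibrium and no separation. The 4'-methoxy group is the only methyl ether in the molecule, so the last step is a plain global debenzylation and needs no selective Lewis-acid cleavage. On both points it is stronger than the chosen route.
- Against it: A5 is only reached at the end of a long sequence such as Alternative 1 or 2. The oxa-Michael addition of a hindered, electron-rich phenol must give the Z acid. The acylation medium is strongly acidic and meets five benzyl ethers, which can be lost or migrate onto the electron-rich rings. The carbon to be acylated lies between a benzyloxy group and the vinyloxy-bearing carbon.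
- Comparison: it is the cleanest regiochemical solution. The chosen strategy is preferred for step economy and because every step before the key step uses well-established flavone chemistry.

Key step: step 9

## Route

Step 1
Reactants: 1 acacetin (5,7-dihydroxy-4'-methoxyflavone)
Product: 2 5,7-di-O-benzylacacetin
Conditions: BnBr (3 equiv), K2CO3, DMF, 80 °C
Reagents that add atoms: benzyl bromide, BrCc1ccccc1
Why: Williamson etherification; the 7-OH reacts readily, and the chelated 5-OH follows with excess halide and heating in a polar aprotic solvent.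

Step 2
Reactants: 2 5,7-di-O-benzylacacetin
Product: 3 8-iodo-5,7-di-O-benzylacacetin
Conditions: I2, CF3CO2Ag, CH2Cl2, 0 °C to rt, dark
Reagents that add atoms: iodine, II
Why: Electrophilic aromatic iodination with silver-activated iodine. With O5 alkylated, C6 is buried between two benzyloxy groups, while C8 is para to the 5-alkoxy and ortho to the 7-alkoxy group and open on the O1 side, so substitution goes to C8.

Step 3
Reactants: 3 8-iodo-5,7-di-O-benzylacacetin
Product: 4 5,7-di-O-benzylacacetin-8-boronic acid pinacol ester
Conditions: B2pin2, PdCl2(dppf) (5 mol%), KOAc, DMSO, 85 °C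
Reagents that add atoms: bis(pinacolato)diboron, CC1(C)OB(OC1(C)C)B1OC(C)(C)C(C)(C)O1
Why: Miyaura borylation: oxidative addition of zerovalent palladium into the C–I bond, acetate-assisted transmetalation and reductive elimination. KOAc is too weak a base to drive a following Suzuki homocoupling.

Step 4
Reactants: 5 apigenin (5,7,4'-trihydroxyflavone)
Product: 6 7,4'-di-O-benzylapigenin
Conditions: BnBr (2.2 equiv), K2CO3, acetone, reflux
Reagents that add atoms: benzyl bromide, BrCc1ccccc1
Why: Williamson etherification of the two unchelated, more acidic phenols; the 5-OH is hydrogen-bonded to the C4 carbonyl and stays free under these mild conditions.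

Step 5
Reactants: 6 7,4'-di-O-benzylapigenin
Product: 7 7,4'-di-O-benzyl-5-O-methylapigenin
Conditions: MeI (5 equiv), K2CO3, DMF, 50 °C
Reagents that add atoms: iodomethane, CI
Why: Williamson O-methylation of the remaining chelated phenol, which needs excess iodide and a polar aprotic solvent.

Step 6
Reactants: 7 7,4'-di-O-benzyl-5-O-methylapigenin
Product: 8 8-iodo-7,4'-di-O-benzyl-5-O-methylapigenin
Conditions: I2, CF3CO2Ag, CH2Cl2, 0 °C to rt, dark
Reagents that add atoms: iodine, II
Why: Electrophilic aromatic iodination as in step 2; the 5-methoxy and 7-benzyloxy groups shield C6 and direct to C8, and ring B, conjugated to the electron-poor C2, is much less reactive than ring A.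

Step 7
Reactants: 4 5,7-di-O-benzylacacetin-8-boronic acid pinacol ester (1.5 equiv); 8 8-iodo-7,4'-di-O-benzyl-5-O-methylapigenin
Product: 9 tetra-O-benzyl 8,8-linked biflavone (unit 1: 5,7-bis(benzyloxy)-4'-methoxy; unit 2: 7,4'-bis(benzyloxy)-5-methoxy), racemic about the axis
Conditions: Pd2(dba)3 (5 mol%), SPhos (20 mol%), K3PO4, toluene–H2O 10:1, 100 °C
Reagents that add atoms: none
Why: Suzuki–Miyaura coupling; the bulky, electron-rich biarylphosphine supports oxidative addition of zerovalent palladium into the hindered iodide and reductive elimination to a tetra-ortho-substituted biaryl. Ethers and flavone carbonyls are inert, and the axis forms as the racemate.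

Step 8
Reactants: 9 tetra-O-benzyl 8,8-linked biflavone
Product: 10 8,8-linked biflavone of 5,7-dihydroxy-4'-methoxyflavone and 7,4'-dihydroxy-5-methoxyflavone
Conditions: H2 (1 atm), 10% Pd/C, THF–MeOH 1:1, rt
Reagents that add atoms: none
Why: Catalytic hydrogenolysis of four aryl benzyl ethers. Aryl methyl ethers are not cleaved, and the flavone C2=C3 bond is reduced far more slowly than benzyl C–O bonds are cleaved, so the reaction is stopped after uptake for four benzyl groups.

Step 9
Reactants: 10 8,8-linked biflavone of 5,7-dihydroxy-4'-methoxyflavone and 7,4'-dihydroxy-5-methoxyflavone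
Product: 12 6,8-linked biflavone (unit 1: 5,7-dihydroxy-4'-methoxyflavon-6-yl; unit 2: 7,4'-dihydroxy-5-methoxyflavon-8-yl), via ring-opened 1,3-diketone 11 (not isolated)
Conditions: 2 M H2SO4, 1,4-dioxane–H2O 1:1, 110 °C, sealed tube, Ar; separate 12 by reversed-phase chromatography, recycle 10
Reagents that add atoms: none
Why: Wessely–Moser isomerization of a 5-hydroxyflavone. Protonation of the C4 carbonyl makes unit 1 a 4-hydroxybenzopyrylium ion, water adds at C2, and the hemiketal opens at O1–C2 to the aroylacetyl-phloroglucinol 11. Rotation about the aryl–carbonyl bond brings the former 5-OH next to the side-chain ketone; its 6-exo-trig addition to that carbonyl and loss of the water taken up before close the new pyranone, so the biaryl carbon becomes C6. The closest known reaction is the acid-promoted interconversion of 8- and 6-substituted 5,7-dihydroxyflavones, for example of 8-C- and 6-C-glycosylflavones. No stereocentre is formed and the axis stays racemic. The step must isomerize unit 1 only: unit 2 also opens, but its 5-oxygen is methylated, so it can reclose only through the original oxygen and returns unchanged. A halide-free acid is used so that neither methyl ether is removed by nucleophilic attack on its methyl group. The two isomers equilibrate, so 12 is separated and recovered 10 is resubmitted.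

Step 10
Reactants: 12 6,8-linked biflavone with 5-O-methyl on unit 2
Product: 13 target, 6-(apigenin-8-yl)acacetin
Conditions: BCl3 (1 M in CH2Cl2, 8 equiv), CH2Cl2, −78 °C to 0 °C; then MeOH, H2O
Reagents that add atoms: none
Why: Chelation-directed Lewis-acid ether cleavage: boron binds the C4 carbonyl and the peri 5-methoxy oxygen of unit 2 in a six-membered chelate and chloride removes the methyl group, while the unchelated 4'-methoxy group of unit 1 is not cleaved at this temperature. The cold, anhydrous medium cannot open the pyranones, so the freed 5-OH of unit 2 does not lead to migration of that half.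

## Compound list

1 | acacetin, 5,7-dihydroxy-2-(4-methoxyphenyl)-4H-chromen-4-one | COc1ccc(cc1)-c1cc(=O)c2c(O)cc(O)cc2o1 | starting material
2 | 5,7-bis(benzyloxy)-2-(4-methoxyphenyl)-4H-chromen-4-one | COc1ccc(cc1)-c1cc(=O)c2c(OCc3ccccc3)cc(OCc3ccccc3)cc2o1 | intermediate
3 | 5,7-bis(benzyloxy)-8-iodo-2-(4-methoxyphenyl)-4H-chromen-4-one | COc1ccc(cc1)-c1cc(=O)c2c(OCc3ccccc3)cc(OCc3ccccc3)c(I)c2o1 | intermediate
4 | 5,7-bis(benzyloxy)-2-(4-methoxyphenyl)-8-(4,4,5,5-tetramethyl-1,3,2-dioxaborolan-2-yl)-4H-chromen-4-one | COc1ccc(cc1)-c1cc(=O)c2c(OCc3ccccc3)cc(OCc3ccccc3)c(B3OC(C)(C)C(C)(C)O3)c2o1 | intermediate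
5 | apigenin, 5,7-dihydroxy-2-(4-hydroxyphenyl)-4H-chromen-4-one | O=c1cc(-c2ccc(O)cc2)oc2cc(O)cc(O)c12 | starting material
6 | 7-(benzyloxy)-2-[4-(benzyloxy)phenyl]-5-hydroxy-4H-chromen-4-one | O=c1cc(-c2ccc(OCc3ccccc3)cc2)oc2cc(OCc3ccccc3)cc(O)c12 | intermediate
7 | 7-(benzyloxy)-2-[4-(benzyloxy)phenyl]-5-methoxy-4H-chromen-4-one | COc1cc(OCc2ccccc2)cc2oc(-c3ccc(OCc4ccccc4)cc3)cc(=O)c12 | intermediate
8 | 7-(benzyloxy)-2-[4-(benzyloxy)phenyl]-8-iodo-5-methoxy-4H-chromen-4-one | COc1cc(OCc2ccccc2)c(I)c2oc(-c3ccc(OCc4ccccc4)cc3)cc(=O)c12 | intermediate
9 | 8-{7-(benzyloxy)-2-[4-(benzyloxy)phenyl]-5-methoxy-4-oxo-4H-chromen-8-yl}-5,7-bis(benzyloxy)-2-(4-methoxyphenyl)-4H-chromen-4-one (racemic axis) | COc1ccc(cc1)-c2cc(=O)c3c(OCc4ccccc4)cc(OCc4ccccc4)c(c3o2)-c5c(OCc6ccccc6)cc(OC)c7c(=O)cc(oc57)-c8ccc(OCc9ccccc9)cc8 | intermediate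
10 | 5,7-dihydroxy-8-[7-hydroxy-2-(4-hydroxyphenyl)-5-methoxy-4-oxo-4H-chromen-8-yl]-2-(4-methoxyphenyl)-4H-chromen-4-one (racemic axis) | COc1ccc(cc1)-c2cc(=O)c3c(O)cc(O)c(c3o2)-c4c(O)cc(OC)c5c(=O)cc(oc45)-c6ccc(O)cc6 | intermediate
11 | 1-{2,4,6-trihydroxy-3-[7-hydroxy-2-(4-hydroxyphenyl)-5-methoxy-4-oxo-4H-chromen-8-yl]phenyl}-3-(4-methoxyphenyl)propane-1,3-dione (not isolated) | COc1ccc(cc1)C(=O)CC(=O)c2c(O)cc(O)c(c2O)-c3c(O)cc(OC)c4c(=O)cc(oc34)-c5ccc(O)cc5 | intermediate
12 | 5,7-dihydroxy-6-[7-hydroxy-2-(4-hydroxyphenyl)-5-methoxy-4-oxo-4H-chromen-8-yl]-2-(4-methoxyphenyl)-4H-chromen-4-one (racemic axis) | COc1ccc(cc1)-c2cc(=O)c3c(O)c(c(O)cc3o2)-c4c(O)cc(OC)c5c(=O)cc(oc45)-c6ccc(O)cc6 | intermediate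
13 | 6-[5,7-dihydroxy-2-(4-hydroxyphenyl)-4-oxo-4H-chromen-8-yl]-5,7-dihydroxy-2-(4-methoxyphenyl)-4H-chromen-4-one (racemic axis) | COc1ccc(-c2cc(=O)c3c(O)c(-c4c(O)cc(O)c5c(=O)cc(-c6ccc(O)cc6)oc45)c(O)cc3o2)cc1 | target

## Step count and least certain steps

Total: 10 steps. Longest linear sequence: 7 steps (steps 1, 2, 3, 7, 8, 9, 10 from acacetin; equally steps 4, 5, 6, 7, 8, 9, 10 from apigenin).

**Step 9 (key step).** The isomerization is an equilibration, so conversion to 12 can stay incomplete. Ring opening of the hindered unit 1 may be slow. On long heating the open diketone can lose its aroyl group, and the methyl ethers can be slowly hydrolysed, after which unit 2 would start to migrate. The two isomers may also be hard to separate.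

Fallback: build the 6-linkage directly from 1 and 8 and rejoin the route at 12.
- Acacetin 1 is benzylated at the unchelated 7-OH only (BnBr 1.1 equiv, K2CO3, acetone) to 7-O-benzylacacetin F1.
- With the 5-OH free, iodination with benzyltrimethylammonium dichloroiodate and CaCO3 in CH2Cl2–MeOH goes ortho to that phenol and gives 6-iodo-7-O-benzylacacetin F2.
- Benzylation of the 5-OH (BnBr, K2CO3, DMF, 80 °C) gives 5,7-di-O-benzyl-6-iodoacacetin F3.
- Iodide 8 is converted under the conditions of step 3 into the unit 2 pinacol boronate F4.
- Suzuki coupling of F3 with F4 under the conditions of step 7 gives the tetra-O-benzyl 6,8-linked biflavone F5.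
- Hydrogenolysis as in step 8 gives 12.

**Step 7.** The di-ortho-alkoxy boronate 4 can undergo protodeboronation in the basic aqueous medium faster than the slow transmetalation at a tetra-ortho-substituted centre. Oxidative addition into the electron-rich, hindered iodide 8 may also stall.

Fallback: a Negishi coupling, which sets out from 3 and 8, returns at 9 and bypasses step 3. Zinc dust and LiCl in THF at 40 °C insert into the C–I bond of 3 to give the 8-flavonylzinc iodide F6; the flavone carbonyl tolerates the organozinc. F6 is coupled with 8 using Pd2(dba)3 and SPhos in THF–NMP at 65 °C to give 9. This route is anhydrous, so protodemetalation is suppressed and transmetalation is faster.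

**Step 10.** The tetraphenol 12 is poorly soluble in CH2Cl2, and its phenols bind boron, so demethylation may stay incomplete. Warming to force it could begin to cleave the 4'-methoxy group of unit 1.

Fallback: from 12 through acetates to 13. Ac2O in pyridine gives the tetraacetate F7, which dissolves in CH2Cl2 and has only one chelating site. BCl3 at −78 °C to 0 °C then cleaves the 5-methoxy group of unit 2 to give the 5-hydroxy tetraacetate F8. K2CO3 in MeOH at rt removes the acetates and gives 13.

**Step 8.** Over-reduction of the C2=C3 bonds to flavanones can compete if debenzylation of the two hindered benzyloxy groups next to the axis is slow. Traces of iodide or phosphine from step 7 can also poison the catalyst.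

Fallback: acidolytic debenzylation of 9 directly to 10 with trifluoroacetic acid and pentamethylbenzene as benzyl cation scavenger at 50 °C. It involves no hydrogen and no metal, the methyl ethers survive, and the medium is anhydrous, so the pyranones stay closed. No new compound is formed on the way.

## Further compounds

F1 | step 9 | 7-(benzyloxy)-5-hydroxy-2-(4-methoxyphenyl)-4H-chromen-4-one | COc1ccc(cc1)-c1cc(=O)c2c(O)cc(OCc3ccccc3)cc2o1
F2 | step 9 | 7-(benzyloxy)-5-hydroxy-6-iodo-2-(4-methoxyphenyl)-4H-chromen-4-one | COc1ccc(cc1)-c1cc(=O)c2c(O)c(I)c(OCc3ccccc3)cc2o1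
F3 | step 9 | 5,7-bis(benzyloxy)-6-iodo-2-(4-methoxyphenyl)-4H-chromen-4-one | COc1ccc(cc1)-c1cc(=O)c2c(OCc3ccccc3)c(I)c(OCc3ccccc3)cc2o1
F4 | step 9 | 7-(benzyloxy)-2-[4-(benzyloxy)phenyl]-5-methoxy-8-(4,4,5,5-tetramethyl-1,3,2-dioxaborolan-2-yl)-4H-chromen-4-one | COc1cc(OCc2ccccc2)c(B2OC(C)(C)C(C)(C)O2)c2oc(-c3ccc(OCc4ccccc4)cc3)cc(=O)c12
F5 | step 9 | 6-{7-(benzyloxy)-2-[4-(benzyloxy)phenyl]-5-methoxy-4-oxo-4H-chromen-8-yl}-5,7-bis(benzyloxy)-2-(4-methoxyphenyl)-4H-chromen-4-one (racemic axis) | COc1ccc(cc1)-c2cc(=O)c3c(OCc4ccccc4)c(c(OCc4ccccc4)cc3o2)-c5c(OCc6ccccc6)cc(OC)c7c(=O)cc(oc57)-c8ccc(OCc9ccccc9)cc8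
F6 | step 7 | [5,7-bis(benzyloxy)-2-(4-methoxyphenyl)-4-oxo-4H-chromen-8-yl]zinc iodide | COc1ccc(cc1)-c1cc(=O)c2c(OCc3ccccc3)cc(OCc3ccccc3)c([Zn]I)c2o1
F7 | step 10 | 5,7-diacetoxy-6-[7-acetoxy-2-(4-acetoxyphenyl)-5-methoxy-4-oxo-4H-chromen-8-yl]-2-(4-methoxyphenyl)-4H-chromen-4-one (racemic axis) | COc1ccc(cc1)-c2cc(=O)c3c(OC(C)=O)c(c(OC(C)=O)cc3o2)-c4c(OC(C)=O)cc(OC)c5c(=O)cc(oc45)-c6ccc(OC(C)=O)cc6
F8 | step 10 | 5,7-diacetoxy-6-[7-acetoxy-2-(4-acetoxyphenyl)-5-hydroxy-4-oxo-4H-chromen-8-yl]-2-(4-methoxyphenyl)-4H-chromen-4-one (racemic axis) | COc1ccc(cc1)-c2cc(=O)c3c(OC(C)=O)c(c(OC(C)=O)cc3o2)-c4c(OC(C)=O)cc(O)c5c(=O)cc(oc45)-c6ccc(OC(C)=O)cc6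
F0 | step 8 | none | none
A1 | alternative 1 | methyl 6-[4-(benzyloxy)phenyl]-2-{1-[2,6-bis(benzyloxy)-4-(triisopropylsilyloxy)phenyl]-2-oxopropyl}-4-oxo-4H-pyran-3-carboxylate (racemic) | COC(=O)c1c(C(C(C)=O)c2c(OCc3ccccc3)cc(O[Si](C(C)C)(C(C)C)C(C)C)cc2OCc2ccccc2)oc(-c2ccc(OCc3ccccc3)cc2)cc1=O
A2 | alternative 1 | 8-[2,6-bis(benzyloxy)-4-(triisopropylsilyloxy)phenyl]-2-[4-(benzyloxy)phenyl]-5,7-dihydroxy-4H-chromen-4-one | Oc1cc(O)c(c2oc(cc(=O)c12)-c3ccc(OCc4ccccc4)cc3)-c5c(OCc6ccccc6)cc(O[Si](C(C)C)(C(C)C)C(C)C)cc5OCc7ccccc7
A3 | alternative 2 | 3,5-bis(benzyloxy)-2-[2,6-bis(benzyloxy)-4-(triisopropylsilyloxy)phenyl]-6-[(triphenylphosphoranylidene)acetyl]phenyl 4-(benzyloxy)benzoate | O=C(C=P(c1ccccc1)(c1ccccc1)c1ccccc1)c1c(OCc2ccccc2)cc(OCc2ccccc2)c(c1OC(=O)c1ccc(OCc2ccccc2)cc1)-c1c(OCc2ccccc2)cc(O[Si](C(C)C)(C(C)C)C(C)C)cc1OCc1ccccc1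
A4 | alternative 2 | 8-[2,6-bis(benzyloxy)-4-(triisopropylsilyloxy)phenyl]-5,7-bis(benzyloxy)-2-[4-(benzyloxy)phenyl]-4H-chromen-4-one | O=c1cc(-c2ccc(OCc3ccccc3)cc2)oc4c1c(OCc5ccccc5)cc(OCc5ccccc5)c4-c6c(OCc7ccccc7)cc(O[Si](C(C)C)(C(C)C)C(C)C)cc6OCc8ccccc8
A5 | alternative 3 | 8-[2,6-bis(benzyloxy)-4-hydroxyphenyl]-5,7-bis(benzyloxy)-2-[4-(benzyloxy)phenyl]-4H-chromen-4-one | O=c1cc(-c2ccc(OCc3ccccc3)cc2)oc2c1c(OCc1ccccc1)cc(OCc1ccccc1)c2-c1c(OCc2ccccc2)cc(O)cc1OCc1ccccc1
A6 | alternative 3 | (2Z)-3-{3,5-bis(benzyloxy)-4-[5,7-bis(benzyloxy)-2-(4-benzyloxyphenyl)-4-oxo-4H-chromen-8-yl]phenoxy}-3-(4-methoxyphenyl)prop-2-enoic acid | COc1ccc(cc1)/C(=C/C(O)=O)Oc1cc(OCc2ccccc2)c(c(OCc2ccccc2)c1)-c1c(OCc2ccccc2)cc(OCc2ccccc2)c2c(=O)cc(oc12)-c1ccc(OCc2ccccc2)cc1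
A7 | alternative 3 | 5,7-bis(benzyloxy)-6-{5,7-bis(benzyloxy)-2-[4-(benzyloxy)phenyl]-4-oxo-4H-chromen-8-yl}-2-(4-methoxyphenyl)-4H-chromen-4-one | COc1ccc(cc1)-c2cc(=O)c3c(OCc4ccccc4)c(c(OCc4ccccc4)cc3o2)-c5c(OCc6ccccc6)cc(OCc6ccccc6)c7c(=O)cc(oc57)-c8ccc(OCc9ccccc9)cc8
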